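**Retrosynthetic overview**

1. The target is 2-(2,4-dihydroxy-5-methoxyphenyl)-5,6,7,8-tetramethoxy-4H-chromen-4-one (ring A = fully substituted benzo ring, ring C = pyranone, ring B = 2-aryl group; no stereocenter). The two ring B phenols are released last from benzyl ethers, and before that ring C is closed by acid through the O1–C2 bond.
2. Feature used: C2–C3–C4 of ring C is a three-carbon chain oxygenated at both ends (O1 on C2, the carbonyl on C4), so it is a 1,3-diketone in disguise. C4 sits on C4a of ring A, whose two neighbours C5 and C8a both bear oxygen, so a nitrile oxide carbon placed at C4 is shielded on both flanks and long-lived.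
3. Key disconnection: the diketone is carried as a 3,5-diarylisoxazole, cut into the ring A aryl nitrile oxide (supplies C4) and the ring B arylacetylene (supplies C3 and C2). The cycloaddition makes C4–C3 and a temporary O–C2 bond; Mo(CO)6 later breaks N–O.
4. Fragments: the dipole precursor comes from 1,2,3,4-tetramethoxybenzene (hydroxylation, MOM ether, ortho-formylation, oxime, chlorination). The alkyne comes from isovanillin (benzylation, Baeyer–Villiger oxidation, benzylation, Vilsmeier–Haack formylation, Ohira–Bestmann alkynylation).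
5. Ring order: rings A and B are bought; the temporary isoxazole is formed in step 11 and opened in step 12; ring C is closed in step 13.

Key step: step 11

Remark on the chemistry: oxime 9, hydroximoyl chloride 10 and enaminone 21 are drawn as the expected (E), (Z) and (Z) isomers; their geometry does not affect the outcome.

**Step 1**
Reactants: 1 1,2,3,4-tetramethoxybenzene
Product: 4 2,3,4,5-tetramethoxyphenol, via aryllithium 2 (not isolated), via lithium aryltrimethoxyborate 3 (not isolated)
Conditions: n-BuLi, TMEDA, THF, 0 °C; B(OMe)3, −78 °C → rt; AcOH, 30% aq H2O2, 0 °C → rt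
Reagents that add atoms: hydrogen peroxide, OO
Why: Methoxy-directed ortho-lithiation at one of the two equivalent ring hydrogens, trapping with the borate and peroxide oxidation of the C–B bond (aryl migration from boron to oxygen) is a standard arene hydroxylation sequence.

**Step 2**
Reactants: 4 2,3,4,5-tetramethoxyphenol
Product: 5 1,2,3,4-tetramethoxy-5-(methoxymethoxy)benzene
Conditions: NaH, MOMCl, THF, 0 °C → rt
Reagents that add atoms: chloromethyl methyl ether (MOMCl), COCCl
Why: Williamson-type O-alkylation of the sodium phenoxide by the reactive α-chloro ether installs the MOM acetal, which serves both as protecting group and as directing group for the next step.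

**Step 3**
Reactants: 5 1,2,3,4-tetramethoxy-5-(methoxymethoxy)benzene
Product: 8 2,3,4,5-tetramethoxy-6-(methoxymethoxy)benzaldehyde, via aryllithium 6 (not isolated), via lithium hemiaminal alkoxide 7 (not isolated)
Conditions: n-BuLi, THF, 0 °C; DMF, −78 °C → rt; H2O
Reagents that add atoms: N,N-dimethylformamide (DMF), CN(C)C=O
Why: Directed ortho-metalation occurs at the only ring hydrogen, which lies between the OMOM and an OMe group that both direct n-BuLi to it, and the aryllithium is formylated by DMF (Bouveault-type formylation).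

**Step 4**
Reactants: 8 2,3,4,5-tetramethoxy-6-(methoxymethoxy)benzaldehyde
Product: 9 (E)-2,3,4,5-tetramethoxy-6-(methoxymethoxy)benzaldehyde oxime
Conditions: NH2OH·HCl, NaOAc, EtOH/H2O, rt → 50 °C
Reagents that add atoms: hydroxylamine hydrochloride, Cl.NO
Why: Condensation of the aldehyde with hydroxylamine (oxime formation) under acetate buffering should give the thermodynamic (E)-aldoxime while the MOM acetal stays intact.

**Step 5**
Reactants: 9 (E)-2,3,4,5-tetramethoxy-6-(methoxymethoxy)benzaldehyde oxime
Product: 10 (Z)-N-hydroxy-2,3,4,5-tetramethoxy-6-(methoxymethoxy)benzenecarboximidoyl chloride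
Conditions: NCS, DMF, 0 °C → rt
Reagents that add atoms: N-chlorosuccinimide (NCS), O=C1CCC(=O)N1Cl
Why: Chlorination of the aldoxime carbon by NCS is the standard route to hydroximoyl chlorides, and the ring has no free position where nuclear chlorination could compete.

**Step 6**
Reactants: 11 isovanillin (3-hydroxy-4-methoxybenzaldehyde)
Product: 12 3-(benzyloxy)-4-methoxybenzaldehyde
Conditions: BnBr, K2CO3, DMF, 60 °C
Reagents that add atoms: benzyl bromide, BrCc1ccccc1
Why: Williamson ether synthesis on the potassium phenoxide.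

**Step 7**
Reactants: 12 3-(benzyloxy)-4-methoxybenzaldehyde
Product: 14 3-(benzyloxy)-4-methoxyphenol, via aryl formate 13 (not isolated)
Conditions: mCPBA, CH2Cl2, rt; then K2CO3 (cat.), MeOH, rt
Reagents that add atoms: meta-chloroperoxybenzoic acid (mCPBA), O=C(OO)c1cccc(Cl)c1
Why: In the Baeyer–Villiger oxidation the electron-rich aryl group with its para methoxy substituent migrates in preference to hydride, and the resulting formate is cleaved by methanolysis.

**Step 8**
Reactants: 14 3-(benzyloxy)-4-methoxyphenol
Product: 15 2,4-bis(benzyloxy)-1-methoxybenzene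
Conditions: BnBr, K2CO3, DMF, 60 °C
Reagents that add atoms: benzyl bromide, BrCc1ccccc1
Why: Williamson ether synthesis on the phenoxide.

**Step 9**
Reactants: 15 2,4-bis(benzyloxy)-1-methoxybenzene
Product: 17 2,4-bis(benzyloxy)-5-methoxybenzaldehyde, via aryl iminium chloride 16 (not isolated)
Conditions: POCl3, DMF, 0 → 70 °C; then aq NaOAc
Reagents that add atoms: N,N-dimethylformamide (DMF), CN(C)C=O; water, O
Why: Vilsmeier–Haack formylation should go to C5, which is para to one benzyloxy group and ortho to the other, as with 1,2,4-trimethoxybenzene; C3 is crowded between two ethers and C6 is activated by only one ortho oxygen.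

**Step 10**
Reactants: 17 2,4-bis(benzyloxy)-5-methoxybenzaldehyde
Product: 18 1,5-bis(benzyloxy)-2-ethynyl-4-methoxybenzene
Conditions: dimethyl (1-diazo-2-oxopropyl)phosphonate, K2CO3, MeOH/THF, rt
Reagents that add atoms: dimethyl (1-diazo-2-oxopropyl)phosphonate, CC(=O)C(=[N+]=[N-])P(=O)(OC)OC
Why: In the Ohira–Bestmann variant of the Seyferth–Gilbert homologation, methanolysis releases the diazomethylphosphonate anion, olefination of the aldehyde gives a diazoalkene, and loss of N2 with 1,2-hydrogen shift gives the terminal alkyne under conditions that leave the benzyl ethers untouched.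

**Step 11**
Reactants: 10 (Z)-N-hydroxy-2,3,4,5-tetramethoxy-6-(methoxymethoxy)benzenecarboximidoyl chloride; 18 1,5-bis(benzyloxy)-2-ethynyl-4-methoxybenzene
Product: 20 5-[2,4-bis(benzyloxy)-5-methoxyphenyl]-3-[2,3,4,5-tetramethoxy-6-(methoxymethoxy)phenyl]isoxazole, via nitrile oxide 19 (not isolated)
Conditions: Et3N (slow addition), toluene, rt → 80 °C
Reagents that add atoms: none
Why: Et3N removes HCl from 10 to give nitrile oxide 19, which adds to the terminal alkyne of 18 in a concerted, asynchronous [3+2] process; this is the Huisgen 1,3-dipolar cycloaddition of a nitrile oxide to an alkyne, the standard isoxazole synthesis. The one new ring, the isoxazole, is closed by intermolecular cycloaddition, with both bonds formed in the same step: the dipole carbon to the terminal alkyne carbon (the later C4–C3 bond) and the dipole oxygen to the internal alkyne carbon (the later C2 oxygen). No stereocenter is created. The selectivity needed is regiochemical, 3,5- over 3,4-diarylisoxazole, and the terminal arylacetylene secures it, because the bulky, fully substituted aryl group on the dipole carbon bonds to the unhindered CH terminus and the frontier-orbital coefficients of an arylacetylene point the same way. The dipole must also survive long enough to meet a moderately reactive dipolarophile, and the OMOM and OMe groups at both ortho positions block its dimerization to the furoxan, so warming to 80 °C can be used to drive the addition.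

**Step 12**
Reactants: 20 5-[2,4-bis(benzyloxy)-5-methoxyphenyl]-3-[2,3,4,5-tetramethoxy-6-(methoxymethoxy)phenyl]isoxazole
Product: 21 (Z)-3-amino-1-[2,4-bis(benzyloxy)-5-methoxyphenyl]-3-[2,3,4,5-tetramethoxy-6-(methoxymethoxy)phenyl]prop-2-en-1-one
Conditions: Mo(CO)6, MeCN/H2O, 80 °C
Reagents that add atoms: none
Why: Zerovalent molybdenum binds the ring nitrogen and cleaves the weak N–O bond reductively, water supplying the hydrogens (known reductive ring opening of isoxazoles to β-enaminoketones), under neutral conditions that spare the benzyl ethers and the MOM acetal.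

**Step 13**
Reactants: 21 (Z)-3-amino-1-[2,4-bis(benzyloxy)-5-methoxyphenyl]-3-[2,3,4,5-tetramethoxy-6-(methoxymethoxy)phenyl]prop-2-en-1-one
Product: 23 2-[2,4-bis(benzyloxy)-5-methoxyphenyl]-5,6,7,8-tetramethoxy-4H-chromen-4-one, via hydroxy diketone 22 (not isolated)
Conditions: 3 M aq HCl, MeOH/THF, 60 °C
Reagents that add atoms: water, O
Why: Acid cleaves the MOM acetal and hydrolyses the vinylogous amide to the 1,3-diketone, whose ring A phenol adds to the ring B carbonyl (6-exo-trig) and loses water to close ring C, as in the final stage of a Baker–Venkataraman flavone synthesis; the ring B oxygens remain benzylated, so closure can occur in one direction only.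

**Step 14**
Reactants: 23 2-[2,4-bis(benzyloxy)-5-methoxyphenyl]-5,6,7,8-tetramethoxy-4H-chromen-4-one
Product: 24 2-(2,4-dihydroxy-5-methoxyphenyl)-5,6,7,8-tetramethoxy-4H-chromen-4-one
Conditions: H2 (1 atm), 10% Pd/C, EtOAc/MeOH, rt
Reagents that add atoms: none
Why: Catalytic hydrogenolysis of the two aryl benzyl ethers should be much faster than hydrogenation of the conjugated C2–C3 double bond of the chromone, so stopping after two equivalents of H2 should leave ring C and all methyl ethers intact.

**Compound list**

1 | 1,2,3,4-tetramethoxybenzene | COc1ccc(OC)c(OC)c1OC | starting material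
2 | (2,3,4,5-tetramethoxyphenyl)lithium | [Li]c1cc(OC)c(OC)c(OC)c1OC | intermediate
3 | lithium trimethoxy(2,3,4,5-tetramethoxyphenyl)borate | [Li+].CO[B-](OC)(OC)c1cc(OC)c(OC)c(OC)c1OC | intermediate
4 | 2,3,4,5-tetramethoxyphenol | COc1cc(O)c(OC)c(OC)c1OC | intermediate
5 | 1,2,3,4-tetramethoxy-5-(methoxymethoxy)benzene | COCOc1cc(OC)c(OC)c(OC)c1OC | intermediate
6 | [2,3,4,5-tetramethoxy-6-(methoxymethoxy)phenyl]lithium | [Li]c1c(OC)c(OC)c(OC)c(OC)c1OCOC | intermediate
7 | lithium (dimethylamino)[2,3,4,5-tetramethoxy-6-(methoxymethoxy)phenyl]methanolate (racemic, center lost on hydrolysis) | [Li+].[O-]C(N(C)C)c1c(OC)c(OC)c(OC)c(OC)c1OCOC | intermediate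
8 | 2,3,4,5-tetramethoxy-6-(methoxymethoxy)benzaldehyde | COCOc1c(OC)c(OC)c(OC)c(OC)c1C=O | intermediate
9 | (E)-2,3,4,5-tetramethoxy-6-(methoxymethoxy)benzaldehyde oxime | COCOc1c(OC)c(OC)c(OC)c(OC)c1/C=N/O | intermediate
10 | (Z)-N-hydroxy-2,3,4,5-tetramethoxy-6-(methoxymethoxy)benzenecarboximidoyl chloride | COCOc1c(OC)c(OC)c(OC)c(OC)c1/C(Cl)=N/O | intermediate
11 | isovanillin (3-hydroxy-4-methoxybenzaldehyde) | COc1ccc(C=O)cc1O | starting material
12 | 3-(benzyloxy)-4-methoxybenzaldehyde | COc1ccc(C=O)cc1OCc1ccccc1 | intermediate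
13 | 3-(benzyloxy)-4-methoxyphenyl formate | COc1ccc(OC=O)cc1OCc1ccccc1 | intermediate
14 | 3-(benzyloxy)-4-methoxyphenol | COc1ccc(O)cc1OCc1ccccc1 | intermediate
15 | 2,4-bis(benzyloxy)-1-methoxybenzene | COc1ccc(OCc2ccccc2)cc1OCc1ccccc1 | intermediate
16 | N-[2,4-bis(benzyloxy)-5-methoxybenzylidene]-N-methylmethanaminium chloride | COc1cc(C=[N+](C)C)c(OCc2ccccc2)cc1OCc1ccccc1.[Cl-] | intermediate
17 | 2,4-bis(benzyloxy)-5-methoxybenzaldehyde | COc1cc(C=O)c(OCc2ccccc2)cc1OCc1ccccc1 | intermediate
18 | 1,5-bis(benzyloxy)-2-ethynyl-4-methoxybenzene | C#Cc1cc(OC)c(OCc2ccccc2)cc1OCc1ccccc1 | intermediate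
19 | 2,3,4,5-tetramethoxy-6-(methoxymethoxy)benzonitrile oxide | COCOc1c(OC)c(OC)c(OC)c(OC)c1C#[N+][O-] | intermediate
20 | 5-[2,4-bis(benzyloxy)-5-methoxyphenyl]-3-[2,3,4,5-tetramethoxy-6-(methoxymethoxy)phenyl]isoxazole | COCOc1c(OC)c(OC)c(OC)c(OC)c1-c1cc(-c2cc(OC)c(OCc3ccccc3)cc2OCc2ccccc2)on1 | intermediate
21 | (Z)-3-amino-1-[2,4-bis(benzyloxy)-5-methoxyphenyl]-3-[2,3,4,5-tetramethoxy-6-(methoxymethoxy)phenyl]prop-2-en-1-one | COCOc1c(OC)c(OC)c(OC)c(OC)c1/C(N)=C/C(=O)c1cc(OC)c(OCc2ccccc2)cc1OCc1ccccc1 | intermediate
22 | 1-[2,4-bis(benzyloxy)-5-methoxyphenyl]-3-(2-hydroxy-3,4,5,6-tetramethoxyphenyl)propane-1,3-dione | COc1c(O)c(C(=O)CC(=O)c2cc(OC)c(OCc3ccccc3)cc2OCc2ccccc2)c(OC)c(OC)c1OC | intermediate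
23 | 2-[2,4-bis(benzyloxy)-5-methoxyphenyl]-5,6,7,8-tetramethoxy-4H-chromen-4-one | COc1cc(-c2cc(=O)c3c(OC)c(OC)c(OC)c(OC)c3o2)c(OCc2ccccc2)cc1OCc1ccccc1 | intermediate
24 | 2-(2,4-dihydroxy-5-methoxyphenyl)-5,6,7,8-tetramethoxy-4H-chromen-4-one | COc1cc(-c2cc(=O)c3c(OC)c(OC)c(OC)c(OC)c3o2)c(O)cc1O | target

**Step count**

Total step count: 14.
Longest linear sequence: 9 steps (steps 1–5 then 11–14 from 1; the isovanillin branch, steps 6–10 then 11–14, is equally long).

**Steps most likely to fail**

Step 11. The dipole carbon is flanked by two ortho substituents and the alkyne carries an ortho benzyloxy group, so the cycloaddition may be slow. On heating, isomerization of the nitrile oxide to the isocyanate could then outrun it, or regiocontrol could erode. The fallback replaces the alkyne by the more reactive alkene and restores the oxidation level afterwards; it sets out from aldehyde 17 (with hydroximoyl chloride 10) and comes back at isoxazole 20. Wittig methylenation of 17 (Ph3PCH3Br, KOtBu, THF) should give 1,5-bis(benzyloxy)-2-ethenyl-4-methoxybenzene F1. Cycloaddition of nitrile oxide 19 (from 10, Et3N) to this styrene, regioselective for the 5-aryl adduct, should give racemic 5-[2,4-bis(benzyloxy)-5-methoxyphenyl]-3-[2,3,4,5-tetramethoxy-6-(methoxymethoxy)phenyl]-4,5-dihydroisoxazole F2. Dehydrogenation with activated MnO2 in refluxing toluene should then give 20.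

Step 13. Three acid-driven events must keep pace: acetal cleavage, hydrolysis of the vinylogous amide and cyclodehydration. The reaction may stall at the protonated enaminone stage, and forcing it risks loss of the ring B benzyl ether ortho to the carbonyl, followed by closure in the wrong direction. The fallback builds the same C2–C3–C4 chain as an ynone and closes ring C by conjugate addition; it sets out from aldehyde 8 and alkyne 18 and comes back at flavone 23. Deprotonation of 18 (n-BuLi, THF, −78 °C) gives lithium [2,4-bis(benzyloxy)-5-methoxyphenyl]acetylide F3. Addition to 8 should give racemic 3-[2,4-bis(benzyloxy)-5-methoxyphenyl]-1-[2,3,4,5-tetramethoxy-6-(methoxymethoxy)phenyl]prop-2-yn-1-ol F4. Oxidation with activated MnO2 (CH2Cl2, rt) should give 3-[2,4-bis(benzyloxy)-5-methoxyphenyl]-1-[2,3,4,5-tetramethoxy-6-(methoxymethoxy)phenyl]prop-2-yn-1-one F5. Brief treatment with HCl in MeOH/THF at rt should remove the MOM group to give 3-[2,4-bis(benzyloxy)-5-methoxyphenyl]-1-(2-hydroxy-3,4,5,6-tetramethoxyphenyl)prop-2-yn-1-one F6. A catalytic amount of DMAP in DMF should then bring about 6-endo-dig oxa-Michael cyclization of this o-alkynoylphenol to 23.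

Step 1. Metalation may be incomplete or go twice, and the very electron-rich phenol may be over-oxidized toward a quinone during the peroxide stage. The fallback installs the oxygen by electrophilic formylation and Baeyer–Villiger oxidation; it sets out from 1 and comes back at phenol 4. Vilsmeier–Haack formylation of 1 (POCl3, DMF, then aq NaOAc) proceeds through N-methyl-N-(2,3,4,5-tetramethoxybenzylidene)methanaminium chloride F7, hydrolysed on work-up to 2,3,4,5-tetramethoxybenzaldehyde F8. Baeyer–Villiger oxidation (mCPBA, CH2Cl2) should give 2,3,4,5-tetramethoxyphenyl formate F9, and methanolysis (K2CO3, MeOH) should give 4.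

**Further compounds**

F1 | step 11 | 1,5-bis(benzyloxy)-2-ethenyl-4-methoxybenzene | C=Cc1cc(OC)c(OCc2ccccc2)cc1OCc1ccccc1
F2 | step 11 | racemic 5-[2,4-bis(benzyloxy)-5-methoxyphenyl]-3-[2,3,4,5-tetramethoxy-6-(methoxymethoxy)phenyl]-4,5-dihydroisoxazole | COCOc1c(OC)c(OC)c(OC)c(OC)c1C1=NOC(c2cc(OC)c(OCc3ccccc3)cc2OCc2ccccc2)C1
F3 | step 13 | lithium [2,4-bis(benzyloxy)-5-methoxyphenyl]acetylide | [Li]C#Cc1cc(OC)c(OCc2ccccc2)cc1OCc1ccccc1
F4 | step 13 | racemic 3-[2,4-bis(benzyloxy)-5-methoxyphenyl]-1-[2,3,4,5-tetramethoxy-6-(methoxymethoxy)phenyl]prop-2-yn-1-ol | COCOc1c(OC)c(OC)c(OC)c(OC)c1C(O)C#Cc1cc(OC)c(OCc2ccccc2)cc1OCc1ccccc1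
F5 | step 13 | 3-[2,4-bis(benzyloxy)-5-methoxyphenyl]-1-[2,3,4,5-tetramethoxy-6-(methoxymethoxy)phenyl]prop-2-yn-1-one | COCOc1c(OC)c(OC)c(OC)c(OC)c1C(=O)C#Cc1cc(OC)c(OCc2ccccc2)cc1OCc1ccccc1
F6 | step 13 | 3-[2,4-bis(benzyloxy)-5-methoxyphenyl]-1-(2-hydroxy-3,4,5,6-tetramethoxyphenyl)prop-2-yn-1-one | COc1c(O)c(C(=O)C#Cc2cc(OC)c(OCc3ccccc3)cc2OCc2ccccc2)c(OC)c(OC)c1OC
F7 | step 1 | N-methyl-N-(2,3,4,5-tetramethoxybenzylidene)methanaminium chloride | COc1cc(C=[N+](C)C)c(OC)c(OC)c1OC.[Cl-]
F8 | step 1 | 2,3,4,5-tetramethoxybenzaldehyde | COc1cc(C=O)c(OC)c(OC)c1OC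
F9 | step 1 | 2,3,4,5-tetramethoxyphenyl formate | COc1cc(OC=O)c(OC)c(OC)c1OC
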